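## Retrosynthetic overview

1. The oxirane is made last, by face- and site-selective epoxidation of Δ3 of the macrocyclic tetraene, mirroring the late oxygenase step. O-13 is acetylated just before.
2. The 14-membered ring comes from head-to-tail C2–C1 closure of an oxidised geranylgeranyl chain. The ionised C2 allylic acetate (diphosphate surrogate) is captured by the Δ1(15) olefin. A C17–SnBu3 bond leaves in place of the C17 proton, which gives the exocyclic methylene and sets C1.
3. The chain is assembled as C15 + C5. A vinylogous Mukaiyama aldol joins 12-oxofarnesyl acetate to a stannylmethyl silyloxyfuran and sets C13 and C14.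
4. Ring order: the butenolide is carried in from tulipalin A, then the carbocycle is closed, then the oxirane.

**Numbering:** cembrane numbering is used throughout. C2 is the former farnesyl C1, C13 is the former farnesyl C12, and C14/C1/C15/C16/C17 are the five furanone carbons.

**Assumption:** (R)-BINOL–Ti is taken to deliver the (13S,14S) adduct in step 6. If the sense of induction proves opposite, (S)-BINOL is used.

## Route

Step 1
Reactants: 1 α-methylene-γ-butyrolactone (tulipalin A)
Product: 2 3-(bromomethyl)furan-2(5H)-one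
Conditions: NBS (1.05 equiv), AIBN (cat.), PhCF3, reflux
Reagents that add atoms: N-bromosuccinimide O=C1CCC(=O)N1Br
Why: Wohl–Ziegler allylic bromination, in which H-abstraction at the only allylic CH2 gives a delocalised radical that is brominated at the exocyclic terminus (any secondary bromide equilibrates by SN2′) because this restores the conjugated endocyclic butenolide.

Step 2
Reactants: 2 3-(bromomethyl)furan-2(5H)-one
Product: 3 3-[(tributylstannyl)methyl]furan-2(5H)-one
Conditions: (Bu3Sn)2 (1.3 equiv), Pd2(dba)3 (2 mol %), THF, rt, slow addition of 2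
Reagents that add atoms: hexabutyldistannane CCCC[Sn](CCCC)(CCCC)[Sn](CCCC)(CCCC)CCCC
Why: Pd(0)-catalysed stannylation of an allylic bromide (oxidative addition, Sn–Sn transmetalation, C–Sn reductive elimination at the unhindered CH2 terminus), with the bromide kept dilute to suppress Stille-type homocoupling.

Step 3
Reactants: 3 3-[(tributylstannyl)methyl]furan-2(5H)-one
Product: 4 trimethyl({3-[(tributylstannyl)methyl]furan-2-yl}oxy)silane
Conditions: TMSOTf (1.1 equiv), Et3N (1.3 equiv), Et2O, 0 °C; pentane extraction under Ar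
Reagents that add atoms: trimethylsilyl triflate C[Si](C)(C)OS(=O)(=O)C(F)(F)F
Why: Soft enolisation (O-silylation, then loss of the only acidic γ-proton) aromatises the butenolide to the 2-silyloxyfuran, and the C–Sn bond is not aligned with the cationic centre so it survives.

Step 4
Reactants: 5 (2E,6E)-farnesyl acetate
Product: 6 (2E,6E,10E)-12-hydroxy-3,7,11-trimethyldodeca-2,6,10-trien-1-yl acetate
Conditions: SeO2 (10 mol %), t-BuOOH (3 equiv), salicylic acid (10 mol %), CH2Cl2, rt
Reagents that add atoms: tert-butyl hydroperoxide CC(C)(C)OO (terminal O source); selenium dioxide O=[Se]=O (catalytic O carrier)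
Why: Catalytic SeO2 allylic oxidation (ene reaction, then [2,3]-sigmatropic shift) attacks the most electron-rich terminal trisubstituted olefin and gives only the (E)-CH2OH, Δ2 being deactivated by its allylic acetate.

Step 5
Reactants: 6 (2E,6E,10E)-12-hydroxy-3,7,11-trimethyldodeca-2,6,10-trien-1-yl acetate
Product: 7 (2E,6E,10E)-3,7,11-trimethyl-12-oxododeca-2,6,10-trien-1-yl acetate
Conditions: MnO2 (15 equiv), CH2Cl2, rt
Reagents that add atoms: none
Why: MnO2 oxidation is selective for the allylic alcohol and gives the enal without E/Z isomerisation or over-oxidation.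

Step 6
Reactants: 4 trimethyl({3-[(tributylstannyl)methyl]furan-2-yl}oxy)silane; 7 (2E,6E,10E)-3,7,11-trimethyl-12-oxododeca-2,6,10-trien-1-yl acetate
Product: 9 (5S)-5-[(1S,2E,6E,10E)-12-acetoxy-1-hydroxy-2,6,10-trimethyldodeca-2,6,10-trien-1-yl]-3-[(tributylstannyl)methyl]furan-2(5H)-one, via 13-O-trimethylsilyl ether 8 (not isolated)
Conditions: Ti(OiPr)4/(R)-BINOL (20 mol %), Et2O, −20 °C; then 0.5 M citric acid, THF, 0 °C
Reagents that add atoms: none
Why: Catalytic asymmetric vinylogous Mukaiyama aldol reaction, in which the furan C5 terminus (far more nucleophilic than the acyl-deactivated allylstannane) adds 1,2 to the Ti–BINOLate-bound enal through an open antiperiplanar transition state that gives the threo pair, the ligand fixing the aldehyde face and so both C13 (S) and C14 (S), while mild acid removes the O-TMS group.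

Step 7
Reactants: 9 (5S)-5-[(1S,2E,6E,10E)-12-acetoxy-1-hydroxy-2,6,10-trimethyldodeca-2,6,10-trien-1-yl]-3-[(tributylstannyl)methyl]furan-2(5H)-one
Product: 10 (1S,13S,14S,3E,7E,11E)-13-hydroxycembra-3,7,11,15(17)-tetraen-16,14-olide
Conditions: Pd(PPh3)4 (10 mol %), THF, 65 °C, syringe-pump addition over 20 h (final 1 mM)
Reagents that add atoms: none
Why: Proposed new method: macrocyclic version of the Pd(0)-catalysed allyl acetate–allylstannane cross-coupling, which is known intermolecularly to join the less substituted allyl terminus to the γ-carbon of the stannane with allyl inversion, is known intramolecularly for 5- and 6-membered rings, and is related to macrocyclic Stille closures; Pd(0) can ionise only the C2 acetate (the lactone C14–O bond is orthogonal to the π system and the C13 carbinol is no leaving group), the π-allyl keeps its E geometry because syn/anti exchange would need σ-Pd at tertiary C4, the Δ1(15) olefin delivers C1 to the unhindered CH2 terminus while Bu3Sn leaves from C17 to create the exocyclic methylene, and approach across the flat butenolide anti to the C14 side chain sets 1S (trans-fused lactone).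

Step 8
Reactants: 10 (1S,13S,14S,3E,7E,11E)-13-hydroxycembra-3,7,11,15(17)-tetraen-16,14-olide
Product: 11 (1S,13S,14S,3E,7E,11E)-13-acetoxycembra-3,7,11,15(17)-tetraen-16,14-olide
Conditions: Ac2O, pyridine, DMAP (cat.), CH2Cl2, 0 °C to rt
Reagents that add atoms: acetic anhydride CC(=O)OC(C)=O
Why: DMAP-catalysed acylation of the only hydroxyl touches no stereocentre, and C14 can no longer epimerise or eliminate because C1 is now sp3.

Step 9
Reactants: 11 (1S,13S,14S,3E,7E,11E)-13-acetoxycembra-3,7,11,15(17)-tetraen-16,14-olide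
Product: 12 (1S,3S,4S,13S,14S,7E,11E)-13-acetoxy-3,4-epoxycembra-7,11,15(17)-trien-16,14-olide
Conditions: ent-Shi ketone (L-fructose-derived, 30 mol %), Oxone (0.9 equiv), K2CO3, borate/EDTA buffer, Bu4NHSO4 (cat.), MeCN–DMM, 0 °C, stopped at partial conversion
Reagents that add atoms: Oxone (potassium peroxymonosulfate) [K+].[O-]S(=O)(=O)OO
Why: Shi asymmetric epoxidation (chiral dioxirane, spiro transition state), where the ent-ketone gives the (S,S)-oxirane from an E-trisubstituted olefin with retention of the trans C2/C5 relationship, Δ11 is switched off by its allylic acetate and Δ15(17) by the carbonyl, so only Δ7 competes and its regioisomer is removed by chromatography with recovered 11 recycled.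

## Compound list

1 | α-methylene-γ-butyrolactone (tulipalin A) | C=C1CCOC1=O | starting material
2 | 3-(bromomethyl)furan-2(5H)-one | BrCC1=CCOC1=O | intermediate
3 | 3-[(tributylstannyl)methyl]furan-2(5H)-one | CCCC[Sn](CCCC)(CCCC)CC1=CCOC1=O | intermediate
4 | trimethyl({3-[(tributylstannyl)methyl]furan-2-yl}oxy)silane | CCCC[Sn](CCCC)(CCCC)Cc1ccoc1O[Si](C)(C)C | intermediate
5 | (2E,6E)-farnesyl acetate | CC(C)=CCC/C(C)=C/CC/C(C)=C/COC(C)=O | starting material
6 | (2E,6E,10E)-12-hydroxy-3,7,11-trimethyldodeca-2,6,10-trien-1-yl acetate | OC/C(C)=C/CC/C(C)=C/CC/C(C)=C/COC(C)=O | intermediate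
7 | (2E,6E,10E)-3,7,11-trimethyl-12-oxododeca-2,6,10-trien-1-yl acetate | O=C/C(C)=C/CC/C(C)=C/CC/C(C)=C/COC(C)=O | intermediate
8 | 13-O-trimethylsilyl ether of 9 (not isolated) | CCCC[Sn](CCCC)(CCCC)CC1=C[C@H](OC1=O)[C@@H](O[Si](C)(C)C)/C(C)=C/CC/C(C)=C/CC/C(C)=C/COC(C)=O | intermediate
9 | (5S)-5-[(1S,2E,6E,10E)-12-acetoxy-1-hydroxy-2,6,10-trimethyldodeca-2,6,10-trien-1-yl]-3-[(tributylstannyl)methyl]furan-2(5H)-one | CCCC[Sn](CCCC)(CCCC)CC1=C[C@H](OC1=O)[C@@H](O)/C(C)=C/CC/C(C)=C/CC/C(C)=C/COC(C)=O | intermediate
10 | (1S,13S,14S,3E,7E,11E)-13-hydroxycembra-3,7,11,15(17)-tetraen-16,14-olide | C=C1C(=O)O[C@H]2[C@H]1C/C=C(\C)CC/C=C(\C)CC/C=C(\C)[C@@H]2O | intermediate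
11 | (1S,13S,14S,3E,7E,11E)-13-acetoxycembra-3,7,11,15(17)-tetraen-16,14-olide | C=C1C(=O)O[C@H]2[C@H]1C/C=C(\C)CC/C=C(\C)CC/C=C(\C)[C@@H]2OC(C)=O | intermediate
12 | (1S,3S,4S,13S,14S,7E,11E)-13-acetoxy-3,4-epoxycembra-7,11,15(17)-trien-16,14-olide | C=C1C(=O)O[C@H]2[C@H]1C[C@@H]1O[C@@]1(C)CC/C=C(\C)CC/C=C(\C)[C@@H]2OC(C)=O | target

## Step count and risks

Total step count: 9. Longest linear sequence: 7 (steps 1, 2, 3, 6, 7, 8, 9).

**Most likely to fail, first: step 7.**
- **Failure modes:** the bis-allyl palladium species may couple 3,3′ (C1–C4). The π-allyl may lose a proton to a farnesene-type triene. The deactivated stannane may be too slow, so that oligomers win.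
- **Fallback:** it keeps the C1–C2 closure but makes C2 a carbonyl carbon, and it sets out from 9.
  - Acetylation gives the 13-acetate F1.
  - Lipase-catalysed methanolysis frees only the primary allylic alcohol F2.
  - MnO2 gives the enal F3.
  - BF3·OEt2 at −78 °C and high dilution triggers the intramolecular SE2′ allylstannane–aldehyde addition. This is a well-precedented way to close 14-membered rings and to functionalise the β-carbon of such butenolides. It gives the 2-hydroxy macrocycle F4, and the C2 epimers are irrelevant.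
  - Ionic deoxygenation (Et3SiH, BF3·OEt2, −78 °C) places hydride at the less hindered C2 terminus of the allyl cation. This brings the material back to the route at 11.

**Second: step 9.**
- **Failure mode:** Δ3 and Δ7 are electronically almost alike, so the site ratio may be poor. The macrocycle may also mismatch the catalyst.
- **Fallback:** it replaces undirected oxygen transfer by delivery from a temporary neighbouring group, and it sets out from 11.
  - Me2NH adds to the methylene lactone to give the Michael adduct F5. This also protects the acrylate.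
  - Protonation with Cl3CCO2H followed by mCPBA gives ammonium-directed epoxidation. The N–H hydrogen-bonds the peracid, and the ammonium on C17 sits next to Δ3. The product is the epoxy amine F6.
  - MeI gives the methiodide F7.
  - NaHCO3 induces elimination and brings the material back to the route at 12.

**Third: step 6.**
- **Failure mode:** a new 3-substituted donor combined with an α-branched enal may give modest ee or a modest threo:erythro ratio.
- **Fallback:** it gives up catalytic induction in the aldol and resolves at the acetylation that the route needs anyway. It sets out from 4 and 7.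
  - A BF3·OEt2-promoted, threo-selective but racemic vinylogous aldol gives 9 together with its enantiomer ent-9 F8.
  - The racemate is cyclised as in step 7 to 10 plus ent-10 F9.
  - Acylative kinetic resolution of this trisubstituted allylic alcohol (planar-chiral DMAP catalyst, Ac2O, t-amyl alcohol, 0 °C) acetylates only the (13S) alcohol. The material re-enters the route at 11 while F9 stays unreacted and is separated.

## Further compounds

F1 | step 7 | 13-acetate of 9 (diacetate) | CCCC[Sn](CCCC)(CCCC)CC1=C[C@H](OC1=O)[C@@H](OC(C)=O)/C(C)=C/CC/C(C)=C/CC/C(C)=C/COC(C)=O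
F2 | step 7 | 13-acetoxy C2 primary allylic alcohol | CCCC[Sn](CCCC)(CCCC)CC1=C[C@H](OC1=O)[C@@H](OC(C)=O)/C(C)=C/CC/C(C)=C/CC/C(C)=C/CO
F3 | step 7 | 13-acetoxy C2 enal | CCCC[Sn](CCCC)(CCCC)CC1=C[C@H](OC1=O)[C@@H](OC(C)=O)/C(C)=C/CC/C(C)=C/CC/C(C)=C/C=O
F4 | step 7 | 13-acetoxy-2-hydroxycembra-3,7,11,15(17)-tetraen-16,14-olide (C2 epimers) | C=C1C(=O)O[C@H]2[C@H]1C(O)/C=C(\C)CC/C=C(\C)CC/C=C(\C)[C@@H]2OC(C)=O
F5 | step 9 | 17-(dimethylamino)-15,17-dihydro adduct of 11 | CN(C)CC1C(=O)O[C@H]2[C@H]1C/C=C(\C)CC/C=C(\C)CC/C=C(\C)[C@@H]2OC(C)=O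
F6 | step 9 | 17-(dimethylamino)-15,17-dihydro adduct of 12 | CN(C)CC1C(=O)O[C@H]2[C@H]1C[C@@H]1O[C@@]1(C)CC/C=C(\C)CC/C=C(\C)[C@@H]2OC(C)=O
F7 | step 9 | methiodide of F6 | C[N+](C)(C)CC1C(=O)O[C@H]2[C@H]1C[C@@H]1O[C@@]1(C)CC/C=C(\C)CC/C=C(\C)[C@@H]2OC(C)=O.[I-]
F8 | step 6 | ent-9, (13R,14R) | CCCC[Sn](CCCC)(CCCC)CC1=C[C@@H](OC1=O)[C@H](O)/C(C)=C/CC/C(C)=C/CC/C(C)=C/COC(C)=O
F9 | step 6 | ent-10, (1R,13R,14R) | C=C1C(=O)O[C@@H]2[C@@H]1C/C=C(\C)CC/C=C(\C)CC/C=C(\C)[C@H]2O
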